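All runs are simulated with constants of no real substance; scatter was added.

I read both flasks at 40 min, so what counts is how many half-lives of target fit into that time.

| setting | midnight | ochre | red |
|---|---|---|---|
| starting material | 0.10 M | 0.30 M | 0.10 M |
| free enzyme | 30 µM | 20 µM | 20 µM |
| temperature | 25 °C | −5 °C | 25 °C |
| remark | run made earlier |  |  |
| time |  | 40 min | 40 min |

midnight run (percent of the starting material charged)

| time / min | target / % | starting material / % |
|---|---|---|
| 1.00 | 102 | 1 |
| 2.00 | 98 | 0 |
| 4.00 | 94 | 0 |
| 8.00 | 93 | 1 |
| 15.0 | 85 | 1 |

(each reading ± 1.5 percentage points)

- the earlier runs were read with a standard deviation of 1.5 percentage points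
- the earlier runs do not show what temperature does; that part of a forecast is a guess
- no earlier run changes the charge of free enzyme; that part of a forecast is a guess

* the flask that ends with the higher amount of target, in percent of the starting material charged, or "neither" when 2 percentage points or less lies between them (ochre / red / neither)
* final target, as a percentage of the starting material charged, in ochre
* final target, as a percentage of the starting material charged, in red

Is the starting material out of the way by then? The midnight run shows 1% of it at 1.00 min. If the pace follows the enzyme charge, red needs at most 1.50 min, far less than the reading time, so red's target is made at the start.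

How fast does target go? In the midnight run it reads 98% at 2.00 min and 85% at 15.0 min. Taken as first-order, that gives a half-life of target, h, of 63.3 min, a reading with its scatter. I count n = t/h. Guessing that the enzyme charge does not change h, red has n = 0.632, which leaves 64.5%.

What does the cold do? No run shows it. On a guessed factor of 10, ochre has n = 0.0632 and keeps 95.7%. The same factor stretches ochre's conversion limit to 45.0 min, but that is an upper limit from a single reading, so I put ochre above red.

The forecast says ochre, with 88% for ochre and 67% for red, holding that “30 degrees colder probably slows both steps about tenfold”.

    free enzyme → unfolded enzyme (k = 8.40 × 10⁻⁶ s⁻¹, Ea = 204 kJ mol⁻¹)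
    starting material + free enzyme → target + free enzyme, rate k2*[starting material]*[free enzyme]/(1 + ([starting material]/Km2) + ([starting material]/Ksi2)^2) (6.80 mM, 9.80 mM, k = 60000 M⁻¹ s⁻¹, Ea = 14.0 kJ mol⁻¹)
    target ⇌ isomer of the product (K = 2.00, k = 1.70 × 10⁻⁴ s⁻¹, Ea = 93.0 kJ mol⁻¹, ΔH = −15.0 kJ mol⁻¹)
    (constants at 25 °C)

The flask gives ochre: ochre ends at 99.5% and red at 69.8%, against my 64.5% for red. Red's end state holds 30.2% as isomer of the product. Left for 400 min, red has n = 6.32, which my count turns into 1.25%, but the computed flask holds 33.5% of target.

A neighbour flask is like red but kept at 10 °C, half of ochre's drop. Taking my guessed factor for ochre and equal factors for equal degrees, n = 0.200, which leaves 87.1%. The computed flask gives 94.7%.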